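Chain numbering: C1–C7 from the catechol ring; O3 carries the acetyl group, O5 is the free hydroxyl. C5–O5 is an aldehyde-derived carbinol and C1–C4 with O3 is a four-carbon 3-oxygenated unit, so O5–C1–C2–C3–C4–C5 maps onto the ring of a 2,3-dihydro-4H-pyran-4-one.
Retrosynthesis: the C1–O5 bond is re-formed (the target is the hydrogenolysis product of a 2-aryl-tetrahydropyran), then the catechol-aryl–C1 bond is cut (Friedel–Crafts on a C1 acetal), then C4–C5 and O5–C1 (hetero-Diels–Alder of an aldehyde with a siloxydiene).
Forward: benzylation and oxidation give the C5–C7 aldehyde; the only ring closes in the catalytic asymmetric cycloaddition; the C3 ketone becomes the cis alcohol and its acetate; C1 is raised to a glycosyl acetate and arylated with 1,2-bis(benzyloxy)benzene; hydrogenolysis removes the benzyl groups and opens the ring at C1–O5.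
Stereochemistry: C5 (R) comes from the chiral Cr(III)–salen catalyst; C3 (R) is relayed from C5 by pseudo-axial hydride delivery to the ring ketone (cis on the ring is anti in the chain); C1 is stereogenic only in passing and ends as CH2.
O5 stays masked as the ring ether until the last step, so only O3 can be acetylated.

Key step: step 3

Assumption: the (S,S) antipode of the Cr(III)–salen catalyst is taken to direct the diene to the Si face of aldehyde 3 (2R in 6), to be checked on 6 by chiral HPLC against the racemate and reversed with the (R,R) complex if needed; the ring carbon corresponding to C1 carries no descriptor in 5, 9, 11 and 12 because it ends as a CH2 group.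

Step 1
Reactants: 1 3-(4-hydroxyphenyl)propan-1-ol
Product: 2 3-[4-(benzyloxy)phenyl]propan-1-ol
Conditions: BnBr (1.05 equiv), K2CO3, acetone, reflux
Reagents that add atoms: benzyl bromide, BrCc1ccccc1
Why: Williamson ether synthesis in which carbonate deprotonates only the phenol (far more acidic than the primary alcohol), so benzylation should occur on the phenolic oxygen alone.

Step 2
Reactants: 2 3-[4-(benzyloxy)phenyl]propan-1-ol
Product: 3 3-[4-(benzyloxy)phenyl]propanal
Conditions: TEMPO (10 mol %), PhI(OAc)2 (1.1 equiv), CH2Cl2, rt; aldehyde used promptly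
Reagents that add atoms: none
Why: TEMPO/oxoammonium oxidation of a primary alcohol stops at the aldehyde under non-aqueous conditions and tolerates the electron-rich benzyl aryl ether.

Step 3
Reactants: 3 3-[4-(benzyloxy)phenyl]propanal; 4 trans-1-methoxy-3-(trimethylsilyloxy)buta-1,3-diene
Product: 6 (2R)-2-{2-[4-(benzyloxy)phenyl]ethyl}-2,3-dihydro-4H-pyran-4-one, via silyl enol ether cycloadduct 5 (not isolated)
Conditions: (S,S)-[N,N′-bis(3,5-di-tert-butylsalicylidene)-1,2-cyclohexanediamine]Cr(III)BF4 (2–5 mol %), 4 Å MS, t-BuOMe, −30 °C; then TFA (cat.), CH2Cl2, 0 °C → rt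
Reagents that add atoms: none
Why: The cationic Cr(III)–salen complex binds the carbonyl oxygen of 3 and the electron-rich diene 4 adds in a [4+2] sense (concerted and asynchronous, or Mukaiyama aldol followed by ring closure, both leading to the same product), its unsubstituted terminus bonding to the carbonyl carbon (C4–C5) and the aldehyde oxygen to the methoxy-bearing carbon (O5–C1) to give cycloadduct 5, from which acid removes the silyl group and methanol to leave enone 6. The closest known reaction type is the Cr(III)–Schiff base catalysed enantioselective hetero-Diels–Alder reaction of unbranched aliphatic aldehydes with 1-methoxy-3-silyloxybutadienes. The one ring formed, the six-membered O5–C1–C2–C3–C4–C5 dihydropyran, closes by intermolecular [4+2] cycloaddition (in the stepwise limit by 6-endo-trig attack of the aldolate oxygen on the methoxy enone carbon). The only new stereocentre that survives, C5, is set by the catalyst alone, which exposes the Si face of the bound aldehyde and so gives the 2R ring carbon; the methoxy-bearing centre of 5 is erased in the elimination. The step needs enantiofacial selectivity only, since regiochemistry is fixed by the polarisation of the diene; the substrate secures clean one-point binding because the aldehyde is unbranched, unhindered and has no donor group close enough to chelate the metal, while molecular sieves and low temperature hold back the uncatalysed background reaction.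

Step 4
Reactants: 6 (2R)-2-{2-[4-(benzyloxy)phenyl]ethyl}-2,3-dihydro-4H-pyran-4-one
Product: 7 (2R,4S)-2-{2-[4-(benzyloxy)phenyl]ethyl}-3,4-dihydro-2H-pyran-4-ol
Conditions: NaBH4, CeCl3·7H2O, MeOH, −78 → −40 °C
Reagents that add atoms: none
Why: Luche 1,2-reduction in which hydride adds pseudo-axially to the half-chair enone that holds the C5 side chain pseudo-equatorial, so the cis (2R,4S) allylic alcohol should form under substrate control, which corresponds to the anti (3R,5R) relationship of the target chain.

Step 5
Reactants: 7 (2R,4S)-2-{2-[4-(benzyloxy)phenyl]ethyl}-3,4-dihydro-2H-pyran-4-ol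
Product: 8 (2R,4S)-2-{2-[4-(benzyloxy)phenyl]ethyl}-3,4-dihydro-2H-pyran-4-yl acetate
Conditions: Ac2O, pyridine, DMAP (cat.), CH2Cl2, 0 °C → rt
Reagents that add atoms: acetic anhydride, CC(=O)OC(C)=O
Why: DMAP-catalysed acylation of the only free hydroxyl under basic conditions that leave the acid-sensitive enol ether and the carbinol configuration untouched.

Step 6
Reactants: 8 (2R,4S)-2-{2-[4-(benzyloxy)phenyl]ethyl}-3,4-dihydro-2H-pyran-4-yl acetate
Product: 9 (4S,6R)-6-{2-[4-(benzyloxy)phenyl]ethyl}tetrahydro-2H-pyran-2,4-diyl diacetate (mixture at C2 of the ring)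
Conditions: AcOH (5 equiv), PPh3·HBr (5 mol %), CH2Cl2, 0 °C → rt; used without prolonged storage
Reagents that add atoms: acetic acid, CC(=O)O
Why: Acid-catalysed Markovnikov addition of a carboxylic acid to a glycal-type enol ether (protonation at C2, capture at C1), run with a mild phosphonium hydrobromide to disfavour Ferrier-type displacement of the allylic acetate; the new acetal centre forms as a mixture, which is immaterial.

Step 7
Reactants: 9 (4S,6R)-6-{2-[4-(benzyloxy)phenyl]ethyl}tetrahydro-2H-pyran-2,4-diyl diacetate; 10 1,2-bis(benzyloxy)benzene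
Product: 11 (4S,6R)-2-[3,4-bis(benzyloxy)phenyl]-6-{2-[4-(benzyloxy)phenyl]ethyl}tetrahydro-2H-pyran-4-yl acetate (mixture at C2 of the ring)
Conditions: 10 (2 equiv), TMSOTf (0.2 equiv), 4 Å MS, CH2Cl2, −40 → −10 °C
Reagents that add atoms: none
Why: Friedel–Crafts C-glycosylation in which the Lewis acid ionises the acetal acetate at C1 (far more labile than the secondary C3 acetate) to an oxocarbenium ion that is attacked by the dialkoxyarene para to a benzyloxy group, the less hindered and more activated position; the configuration at C1 is irrelevant.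

Step 8
Reactants: 11 (4S,6R)-2-[3,4-bis(benzyloxy)phenyl]-6-{2-[4-(benzyloxy)phenyl]ethyl}tetrahydro-2H-pyran-4-yl acetate
Product: 13 (3R,5R)-1-(3,4-dihydroxyphenyl)-5-hydroxy-7-(4-hydroxyphenyl)heptan-3-yl acetate (target), via triphenol tetrahydropyran 12 (not isolated)
Conditions: H2 (1–4 bar), Pd(OH)2/C, EtOAc–THF, rt, neutral; filtration and chromatography under argon
Reagents that add atoms: none
Why: Catalytic hydrogenolysis should first cleave the three benzyl aryl ethers and then the ring C1–O5 bond, which is benzylic to an electron-rich aryl group, turning C1 into CH2 and releasing O5–H, while the alkyl acetate and the non-benzylic C3 and C5 centres are not touched and neutral conditions avoid 1,3-acetyl migration.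

Compound list
1 | 3-(4-hydroxyphenyl)propan-1-ol | OCCCc1ccc(O)cc1 | starting material
2 | 3-[4-(benzyloxy)phenyl]propan-1-ol | OCCCc1ccc(OCc2ccccc2)cc1 | intermediate
3 | 3-[4-(benzyloxy)phenyl]propanal | O=CCCc1ccc(OCc2ccccc2)cc1 | intermediate
4 | trans-1-methoxy-3-(trimethylsilyloxy)buta-1,3-diene | CO/C=C/C(=C)O[Si](C)(C)C | starting material
5 | (2R)-2-{2-[4-(benzyloxy)phenyl]ethyl}-6-methoxy-4-(trimethylsilyloxy)-3,6-dihydro-2H-pyran (C6 unassigned, not isolated) | COC1C=C(O[Si](C)(C)C)C[C@@H](CCc2ccc(OCc3ccccc3)cc2)O1 | intermediate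
6 | (2R)-2-{2-[4-(benzyloxy)phenyl]ethyl}-2,3-dihydro-4H-pyran-4-one | O=C1C=CO[C@H](CCc2ccc(OCc3ccccc3)cc2)C1 | intermediate
7 | (2R,4S)-2-{2-[4-(benzyloxy)phenyl]ethyl}-3,4-dihydro-2H-pyran-4-ol | O[C@@H]1C=CO[C@H](CCc2ccc(OCc3ccccc3)cc2)C1 | intermediate
8 | (2R,4S)-2-{2-[4-(benzyloxy)phenyl]ethyl}-3,4-dihydro-2H-pyran-4-yl acetate | CC(=O)O[C@@H]1C=CO[C@H](CCc2ccc(OCc3ccccc3)cc2)C1 | intermediate
9 | (4S,6R)-6-{2-[4-(benzyloxy)phenyl]ethyl}tetrahydro-2H-pyran-2,4-diyl diacetate (C2 mixture) | CC(=O)OC1C[C@@H](OC(C)=O)C[C@@H](CCc2ccc(OCc3ccccc3)cc2)O1 | intermediate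
10 | 1,2-bis(benzyloxy)benzene | c1ccc(COc2ccccc2OCc2ccccc2)cc1 | starting material
11 | (4S,6R)-2-[3,4-bis(benzyloxy)phenyl]-6-{2-[4-(benzyloxy)phenyl]ethyl}tetrahydro-2H-pyran-4-yl acetate (C2 mixture) | CC(=O)O[C@@H]1CC(c2ccc(OCc3ccccc3)c(OCc3ccccc3)c2)O[C@H](CCc2ccc(OCc3ccccc3)cc2)C1 | intermediate
12 | (4S,6R)-2-(3,4-dihydroxyphenyl)-6-[2-(4-hydroxyphenyl)ethyl]tetrahydro-2H-pyran-4-yl acetate (C2 mixture, not isolated) | CC(=O)O[C@@H]1CC(c2ccc(O)c(O)c2)O[C@H](CCc2ccc(O)cc2)C1 | intermediate
13 | (3R,5R)-1-(3,4-dihydroxyphenyl)-5-hydroxy-7-(4-hydroxyphenyl)heptan-3-yl acetate | CC(=O)O[C@H](CCc1ccc(O)c(O)c1)C[C@H](O)CCc1ccc(O)cc1 | target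

Total step count: 8. Longest linear sequence: 8 steps (1 → 13); compounds 4 and 10 are purchased.

Steps most likely to fail

Step 7. The arene may trap the oxocarbenium ion too slowly, so that proton loss back to the enol ether or acid-induced loss of the C3 acetate takes over. The electron-rich benzylic ether of the product may also re-ionise and be arylated a second time. The fallback sets out from 9 and comes back at 11, replacing electrophilic aromatic substitution by cross-coupling with a preformed aryl nucleophile. Compound 9 is treated with TMSBr (CH2Cl2, 0 °C) to give the glycosyl bromide (4S,6R)-2-bromo-6-{2-[4-(benzyloxy)phenyl]ethyl}tetrahydro-2H-pyran-4-yl acetate F1, used crude. Commercial 4-bromo-1,2-bis(benzyloxy)benzene (Brc1ccc(OCc2ccccc2)c(OCc2ccccc2)c1) is converted with Mg/LiCl in THF into [3,4-bis(benzyloxy)phenyl]magnesium bromide F2 and transmetalated with ZnBr2 to [3,4-bis(benzyloxy)phenyl]zinc bromide F3. Nickel-catalysed Negishi coupling of F1 with F3 (NiCl2·glyme, terpyridine-type ligand, DMA–THF, rt) should then give 11; esters are tolerated and the position of the bromide fixes the arene regiochemistry.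

Step 6. Ionisation of the allylic C3 acetate (Ferrier-type allylic displacement) or oligomerisation of the electron-rich enol ether may outrun protonation at C2 and capture by acetic acid. The fallback sets out from 8 and comes back at 9, activating the double bond with an iodonium ion in place of a proton. NIS and AcOH (CH2Cl2–MeCN, 0 °C) should give by trans iodoacetoxylation (4S,6R)-6-{2-[4-(benzyloxy)phenyl]ethyl}-3-iodotetrahydro-2H-pyran-2,4-diyl diacetate F4. Radical deiodination (Bu3SnH, AIBN cat., toluene, 80 °C) then gives 9.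

Step 8. Hydrogenolysis may stall after loss of the benzyl groups because the cyclic benzylic C1–O5 bond is cleaved slowly, and forcing it with acid or heat invites acetyl migration from O3 to O5 or ring saturation. The fallback sets out from 11 and comes back at 13, separating the two events. Ionic hydrogenation (Et3SiH, TFA, CH2Cl2, −20 → 0 °C) ionises the ring ether to the alkoxy-stabilised benzylic cation at C1, which takes up hydride to give (3R,5R)-1-[3,4-bis(benzyloxy)phenyl]-7-[4-(benzyloxy)phenyl]-5-hydroxyheptan-3-yl acetate F5. Ordinary debenzylation (H2, Pd/C, EtOAc, rt) of F5 then gives 13.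

Further compounds
F1 | step 7 | (4S,6R)-2-bromo-6-{2-[4-(benzyloxy)phenyl]ethyl}tetrahydro-2H-pyran-4-yl acetate | CC(=O)O[C@@H]1CC(Br)O[C@H](CCc2ccc(OCc3ccccc3)cc2)C1
F2 | step 7 | [3,4-bis(benzyloxy)phenyl]magnesium bromide | Br[Mg]c1ccc(OCc2ccccc2)c(OCc2ccccc2)c1
F3 | step 7 | [3,4-bis(benzyloxy)phenyl]zinc bromide | Br[Zn]c1ccc(OCc2ccccc2)c(OCc2ccccc2)c1
F4 | step 6 | (4S,6R)-6-{2-[4-(benzyloxy)phenyl]ethyl}-3-iodotetrahydro-2H-pyran-2,4-diyl diacetate | CC(=O)OC1O[C@H](CCc2ccc(OCc3ccccc3)cc2)C[C@H](OC(C)=O)C1I
F5 | step 8 | (3R,5R)-1-[3,4-bis(benzyloxy)phenyl]-7-[4-(benzyloxy)phenyl]-5-hydroxyheptan-3-yl acetate | CC(=O)O[C@H](CCc1ccc(OCc2ccccc2)c(OCc2ccccc2)c1)C[C@H](O)CCc1ccc(OCc2ccccc2)cc1
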